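The ring C1–C2–C3=C4–C4a–C8a is read as one ring of a naphthalene across whose C1–C2 bond an aryl anion and a proton have been added. The veratryl ring is therefore joined to C1 by dearomatising conjugate addition of 3,4-dimethoxyphenyllithium to a flat 6,7-dimethoxy-3-methylnaphthalene that carries an (R)-4-tert-butyloxazoline at C2. This one operation forms the C1–aryl bond. It also sets C1 (auxiliary control) and C2 (equilibrating protonation to the trans, diaxial isomer), and it leaves the C3=C4 styrene bond where the target has it. The oxazoline carbon is then reduced to the C2 methyl group.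

Key step: step 4

Assumption: the target is the trans isomer, (1R,2S) in dihydronaphthalene numbering (C1 bears the aryl group, C2 the sp3-bound methyl group), and the sense of induction in the key step follows the accepted model of delivery anti to the oxazoline 4-substituent; should it prove opposite, (S)-tert-leucinol replaces the (R)-amino alcohol without other change.

Step 1
Reactants: 1 5,6-dimethoxyphthalide
Product: 2 lactol 5,6-dimethoxy-1,3-dihydroisobenzofuran-1-ol
Conditions: DIBAL-H (1.1 equiv), CH2Cl2, −78 °C; aq Rochelle salt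
Reagents that add atoms: none
Why: Partial lactone reduction with DIBAL-H stops at the aluminium hemiacetal at low temperature and should give the lactol on work-up; its new hemiacetal carbon has no stereochemical consequence.

Step 2
Reactants: 2 lactol; 3 crotononitrile (E/Z mixture, excess)
Product: 6 nitrile 6,7-dimethoxy-3-methylnaphthalene-2-carbonitrile, via isobenzofuran 4 (not isolated), via oxa-bridged adduct 5 (not isolated)
Conditions: TsOH·H2O (10 mol %), toluene, reflux, Dean–Stark trap
Reagents that add atoms: none
Why: Acid-catalysed dehydration of the hydroxyphthalan releases the electron-rich isobenzofuran 4 at low concentration, a Diels–Alder reaction with excess crotononitrile traps it, and the same acid opens and dehydrates the oxygen bridge of 5, so that all regio- and stereoisomers of 5 converge on one naphthalene because of the symmetric 6,7-dimethoxy pattern.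

Step 3
Reactants: 6 nitrile; 7 (R)-tert-leucinol
Product: 8 naphthyloxazoline (4R)-4-tert-butyl-2-(6,7-dimethoxy-3-methylnaphthalen-2-yl)-4,5-dihydrooxazole
Conditions: ZnCl2 (10 mol %), PhCl, reflux
Reagents that add atoms: none
Why: Zinc-catalysed Witte–Seeliger condensation of a nitrile with a 1,2-amino alcohol forms the oxazoline with loss of ammonia and does not touch the stereocenter of 7.

Step 4
Reactants: 8 naphthyloxazoline; 9 4-bromoveratrole
Product: 13 trans adduct (4R)-4-tert-butyl-2-[(1R,2S)-1-(3,4-dimethoxyphenyl)-6,7-dimethoxy-3-methyl-1,2-dihydronaphthalen-2-yl]-4,5-dihydrooxazole, via aryllithium 10 (not isolated), via lithium aza-enolate 11 (not isolated), via cis epimer 12 (not isolated)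
Conditions: 9, t-BuLi (2.0 equiv per 9, leaves no alkyl halide), THF, −78 °C; add 8, −78 → −30 °C; t-BuOH, −78 °C → rt, KOt-Bu (20 mol %), argon; aq NH4Cl; chromatography to remove minor diastereomers
Reagents that add atoms: none
Why: Aryllithium 10 binds to the oxazoline nitrogen of 8 in the s-cis azadiene conformer N=C–C2=C1 and hands its aryl group to C1 in a 1,4-addition that sacrifices the aromaticity of the substituted ring only and gives the lithium aza-enolate 11. This is the oxazoline-directed dearomatising conjugate addition of organolithium reagents to naphthalenes (Meyers naphthyloxazoline addition), a known reaction of 2-naphthyloxazolines with aryllithiums; it closes no ring. C1 is set by the auxiliary, because the nitrogen-bound aryllithium reaches the naphthalene face anti to the 4-tert-butyl group, which for the (R)-oxazoline leads to 1R. C2 is set by the substrate under equilibration: protonation anti to the pseudoaxial aryl group should give first mainly the cis isomer 12, and tert-butoxide reversibly removes the C2–H (alpha to C=N and allylic) until the trans isomer 13 prevails, in which aryl and oxazoline are both pseudoaxial and escape the peri C8–H and the C3 methyl group. Attack at C1 rather than C3 follows from the high double-bond character of C1–C2 and keeps the dimethoxybenzene ring aromatic, and after protonation the double bond stays at C3=C4 because conjugation with that ring outweighs conjugation with the C=N bond. The selectivity most in need is addition over deprotonation of the C3 methyl group, which is served by the low kinetic basicity of an aryllithium, the low temperature and the preference of the metal-bearing nitrogen for the unhindered C1–H side.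

Step 5
Reactants: 13 trans adduct
Product: 17 alcohol [(1R,2S)-1-(3,4-dimethoxyphenyl)-6,7-dimethoxy-3-methyl-1,2-dihydronaphthalen-2-yl]methanol, via oxazolinium triflate 14 (not isolated), via oxazolidine 15 (not isolated), via aldehyde 16 (not isolated)
Conditions: MeOTf, CH2Cl2, rt; NaBH4, THF–MeOH, 0 °C; oxalic acid, THF–H2O, rt; NaHCO3, then NaBH4, 0 °C
Reagents that add atoms: water, O; methyl triflate, COS(=O)(=O)C(F)(F)F (its methyl group is carried only by 14 and 15 and leaves with the auxiliary)
Why: Reductive oxazoline cleavage (N-methylation, borohydride reduction to the oxazolidine, mild acid hydrolysis) frees aldehyde 16, which is reduced at once so that this beta,gamma-unsaturated aldehyde has no time to epimerise or to shift its double bond, and C1 and C2 are not touched.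

Step 6
Reactants: 17 alcohol
Product: 18 mesylate [(1R,2S)-1-(3,4-dimethoxyphenyl)-6,7-dimethoxy-3-methyl-1,2-dihydronaphthalen-2-yl]methyl methanesulfonate
Conditions: MsCl, Et3N, CH2Cl2, 0 °C
Reagents that add atoms: methanesulfonyl chloride, CS(=O)(=O)Cl
Why: Sulfonylation of an unhindered primary alcohol proceeds at oxygen only and leaves both stereocenters and the styrene bond alone.

Step 7
Reactants: 18 mesylate
Product: 19 target (1R,2S)-1-(3,4-dimethoxyphenyl)-6,7-dimethoxy-2,3-dimethyl-1,2-dihydronaphthalene
Conditions: LiEt3BH (3 equiv), THF, 0 °C → rt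
Reagents that add atoms: none
Why: SN2 displacement of a primary sulfonate by hydride turns CH2OMs into CH3 without touching a stereocenter, and this polar method is preferred to radical deoxygenation because a primary radical at this carbon could add to the neighbouring C3=C4 styrene bond.

Compound list
1 | 5,6-dimethoxyphthalide (5,6-dimethoxy-3H-isobenzofuran-1-one) | O=C1OCc2cc(OC)c(OC)cc12 | starting material
2 | 5,6-dimethoxy-1,3-dihydroisobenzofuran-1-ol (lactol, racemic) | OC1OCc2cc(OC)c(OC)cc12 | intermediate
3 | crotononitrile (but-2-enenitrile, E/Z mixture) | CC=CC#N | starting material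
4 | 5,6-dimethoxyisobenzofuran | COC1=CC2=COC=C2C=C1OC | intermediate
5 | 1,4-epoxy-6,7-dimethoxy-3-methyl-1,2,3,4-tetrahydronaphthalene-2-carbonitrile (stereoisomer mixture) | N#CC1C(C)C2OC1c1cc(OC)c(OC)cc12 | intermediate
6 | 6,7-dimethoxy-3-methylnaphthalene-2-carbonitrile | COc1cc2cc(C)c(C#N)cc2cc1OC | intermediate
7 | (R)-tert-leucinol, (2R)-2-amino-3,3-dimethylbutan-1-ol | CC(C)(C)[C@@H](N)CO | starting material
8 | (4R)-4-tert-butyl-2-(6,7-dimethoxy-3-methylnaphthalen-2-yl)-4,5-dihydrooxazole | CC(C)(C)[C@@H]1COC(=N1)c1cc2cc(OC)c(OC)cc2cc1C | intermediate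
9 | 4-bromoveratrole (4-bromo-1,2-dimethoxybenzene) | COc1ccc(Br)cc1OC | starting material
10 | 3,4-dimethoxyphenyllithium | COc1ccc([Li])cc1OC | intermediate
11 | lithium aza-enolate of 13 (C2 doubly bonded to the carbon of the N-lithiooxazolidine, C1 configured as in 13) | COc1ccc([C@@H]2c3cc(OC)c(OC)cc3C=C(C)C2=C4OC[C@H](N4[Li])C(C)(C)C)cc1OC | intermediate
12 | cis epimer, (4R)-4-tert-butyl-2-[(1R,2R)-1-(3,4-dimethoxyphenyl)-6,7-dimethoxy-3-methyl-1,2-dihydronaphthalen-2-yl]-4,5-dihydrooxazole | COc1ccc([C@@H]2c3cc(OC)c(OC)cc3C=C(C)[C@@H]2C4=N[C@@H](CO4)C(C)(C)C)cc1OC | intermediate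
13 | trans adduct, (4R)-4-tert-butyl-2-[(1R,2S)-1-(3,4-dimethoxyphenyl)-6,7-dimethoxy-3-methyl-1,2-dihydronaphthalen-2-yl]-4,5-dihydrooxazole | COc1ccc([C@@H]2c3cc(OC)c(OC)cc3C=C(C)[C@H]2C4=N[C@@H](CO4)C(C)(C)C)cc1OC | intermediate
14 | N-methyloxazolinium triflate of 13 | COc1ccc([C@@H]2c3cc(OC)c(OC)cc3C=C(C)[C@H]2C4=[N+](C)[C@@H](CO4)C(C)(C)C)cc1OC.[O-]S(=O)(=O)C(F)(F)F | intermediate
15 | N-methyloxazolidine from 14 (epimers at the aminal carbon) | COc1ccc([C@@H]2c3cc(OC)c(OC)cc3C=C(C)[C@H]2C4N(C)[C@@H](CO4)C(C)(C)C)cc1OC | intermediate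
16 | (1R,2S)-1-(3,4-dimethoxyphenyl)-6,7-dimethoxy-3-methyl-1,2-dihydronaphthalene-2-carbaldehyde | COc1ccc([C@@H]2c3cc(OC)c(OC)cc3C=C(C)[C@H]2C=O)cc1OC | intermediate
17 | [(1R,2S)-1-(3,4-dimethoxyphenyl)-6,7-dimethoxy-3-methyl-1,2-dihydronaphthalen-2-yl]methanol | COc1ccc([C@@H]2c3cc(OC)c(OC)cc3C=C(C)[C@H]2CO)cc1OC | intermediate
18 | methanesulfonate of 17 | COc1ccc([C@@H]2c3cc(OC)c(OC)cc3C=C(C)[C@H]2COS(C)(=O)=O)cc1OC | intermediate
19 | (1R,2S)-1-(3,4-dimethoxyphenyl)-6,7-dimethoxy-2,3-dimethyl-1,2-dihydronaphthalene | COc1ccc([C@@H]2c3cc(OC)c(OC)cc3C=C(C)[C@H]2C)cc1OC | target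

Total step count: 7. Longest linear sequence: 7 steps (1 → 19). Compounds 3, 7 and 9 enter as purchased.

Steps most likely to fail

Step 4. The aryllithium may act as a base toward the C3 methyl group, whose protons are acidified by the neighbouring oxazoline (lateral metalation). It may also fail to add to the electron-rich naphthalene. In either case 8 is only returned on quenching. Incomplete facial control and slow equilibration at C2 are secondary concerns.

The fallback sets out from 2 and comes back at 19. It carries both methyl groups through the bond-forming event as oxazolines, so that no acidic side-chain proton is present and the acceptor is doubly activated.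
- Lactol 2 and fumaronitrile, a far faster dienophile, under the conditions of step 2 should give 6,7-dimethoxynaphthalene-2,3-dicarbonitrile F1.
- Two equivalents of 7 (ZnCl2, PhCl, reflux) then give the C2-symmetric 2,3-bis[(4R)-4-tert-butyl-4,5-dihydrooxazol-2-yl]-6,7-dimethoxynaphthalene F2.
- Addition of 10 to C1 (C1 and C4 are homotopic) and equilibrating protonation as in step 4 should give the (1R,2S)-trans-1-aryl-2,3-bis(oxazolinyl)-1,2-dihydronaphthalene F3. Its C3=C4 bond is held in place by conjugation with the second oxazoline.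
- Twofold N-methylation, borohydride reduction and oxalic acid hydrolysis give the (1R,2S)-2,3-dicarbaldehyde F4.
- Luche reduction gives the (1R,2S)-2,3-bis(hydroxymethyl) compound F5, and mesylation at low temperature gives the bis(methanesulfonate) F6.
- LiEt3BH displaces both sulfonates to give 19.

Step 2. The transient isobenzofuran may oligomerise faster than the beta-substituted, singly activated nitrile dienophile intercepts it.

The fallback sets out from 2 and comes back at 8. It replaces the nitrile by (E)-crotonaldehyde, whose carbonyl group is activated by the same acid that releases the diene, and it changes the way the oxazoline is built.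
- Cycloaddition and dehydration should give 6,7-dimethoxy-3-methylnaphthalene-2-carbaldehyde F7.
- Condensation with 7 over molecular sieves gives the (4R)-4-tert-butyl-2-(6,7-dimethoxy-3-methylnaphthalen-2-yl)oxazolidine F8.
- Oxidation with I2 and K2CO3 in t-BuOH dehydrogenates F8 to 8.

Step 5. N-Methylation next to the tert-butyl group may be sluggish. The liberated beta,gamma-unsaturated aldehyde may also enolise, with loss of configuration at C2 or migration of the double bond to C2=C3, before it is reduced.

The fallback sets out from 13 and comes back at 17, and it avoids the aldehyde oxidation level altogether.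
- Hydrolytic ring opening (TFA, H2O, THF) gives the (2R)-2-amino-3,3-dimethylbutyl (1R,2S)-dihydronaphthalene-2-carboxylate F9.
- Immediate N-acetylation (Ac2O, pyridine) blocks O-to-N acyl migration and gives the N-acetyl amino ester F10.
- LiAlH4 reduces the ester to 17.

Further compounds
F1 | step 4 | 6,7-dimethoxynaphthalene-2,3-dicarbonitrile | COc1cc2cc(C#N)c(C#N)cc2cc1OC
F2 | step 4 | 2,3-bis[(4R)-4-tert-butyl-4,5-dihydrooxazol-2-yl]-6,7-dimethoxynaphthalene | COc1cc2cc(C3=N[C@@H](CO3)C(C)(C)C)c(cc2cc1OC)C4=N[C@@H](CO4)C(C)(C)C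
F3 | step 4 | (1R,2S)-1-(3,4-dimethoxyphenyl)-6,7-dimethoxy-2,3-bis[(4R)-4-tert-butyl-4,5-dihydrooxazol-2-yl]-1,2-dihydronaphthalene | COc1ccc([C@@H]2c3cc(OC)c(OC)cc3C=C(C5=N[C@@H](CO5)C(C)(C)C)[C@H]2C4=N[C@@H](CO4)C(C)(C)C)cc1OC
F4 | step 4 | (1R,2S)-1-(3,4-dimethoxyphenyl)-6,7-dimethoxy-1,2-dihydronaphthalene-2,3-dicarbaldehyde | COc1ccc([C@@H]2c3cc(OC)c(OC)cc3C=C(C=O)[C@H]2C=O)cc1OC
F5 | step 4 | [(1R,2S)-1-(3,4-dimethoxyphenyl)-6,7-dimethoxy-1,2-dihydronaphthalene-2,3-diyl]dimethanol | COc1ccc([C@@H]2c3cc(OC)c(OC)cc3C=C(CO)[C@H]2CO)cc1OC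
F6 | step 4 | bis(methanesulfonate) of F5 | COc1ccc([C@@H]2c3cc(OC)c(OC)cc3C=C(COS(C)(=O)=O)[C@H]2COS(C)(=O)=O)cc1OC
F7 | step 2 | 6,7-dimethoxy-3-methylnaphthalene-2-carbaldehyde | COc1cc2cc(C)c(C=O)cc2cc1OC
F8 | step 2 | (4R)-4-tert-butyl-2-(6,7-dimethoxy-3-methylnaphthalen-2-yl)oxazolidine | CC(C)(C)[C@@H]1COC(N1)c1cc2cc(OC)c(OC)cc2cc1C
F9 | step 5 | (2R)-2-amino-3,3-dimethylbutyl (1R,2S)-1-(3,4-dimethoxyphenyl)-6,7-dimethoxy-3-methyl-1,2-dihydronaphthalene-2-carboxylate | COc1ccc([C@@H]2c3cc(OC)c(OC)cc3C=C(C)[C@H]2C(=O)OC[C@H](N)C(C)(C)C)cc1OC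
F10 | step 5 | (2R)-2-acetamido-3,3-dimethylbutyl (1R,2S)-1-(3,4-dimethoxyphenyl)-6,7-dimethoxy-3-methyl-1,2-dihydronaphthalene-2-carboxylate | COc1ccc([C@@H]2c3cc(OC)c(OC)cc3C=C(C)[C@H]2C(=O)OC[C@H](NC(C)=O)C(C)(C)C)cc1OC
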